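**Retrosynthetic overview**
- The target is disconnected first at C2–H/C3–H: it comes from the corresponding flavone by an enantioselective 1,4-hydride addition that dearomatises the 4-pyranone ring and sets 2S in the last step (key step).
- The flavone comes from a 3-terpenyl-phloroacetophenone and benzoyl chloride: C-benzoylation of the polyanion, then cyclodehydration through the unhindered hydroxyl closes the pyranone ring.
- The terpenyl-phloroacetophenone comes from phloroacetophenone (C2v-symmetric, positions 3 and 5 identical, so only one regioisomer can form) and (S)-α-phellandrene by acid-catalysed hydroarylation, with the aryl group entering anti to the isopropyl group (trans, 1S,6S).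
- Ring order: the cyclohexene ring is bought with its stereocentre; the pyranone ring is closed in step 2 and reduced to the dihydropyranone in step 3.

Assumption: (S)-(+)-α-phellandrene is purchasable in high ee, and (S)-DTBM-SEGPHOS is taken as the ligand antipode that gives 2S (its mirror image is used if the sense proves opposite).

**Step 1**
Reactants: 1 phloroacetophenone; 2 (S)-(+)-α-phellandrene
Product: 3 1-{2,4,6-trihydroxy-3-[(1S,6S)-3-methyl-6-(propan-2-yl)cyclohex-2-en-1-yl]phenyl}ethan-1-one
Conditions: p-TsOH·H2O (10 mol%), CH2Cl2/dioxane (4:1), 0 °C → rt, equimolar amounts, the diene added by syringe pump over 3 h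
Reagents that add atoms: none
Why: Friedel–Crafts hydroarylation of a 1,3-diene: protonation of the diene at C1 gives the methyl-substituted cyclohexenyl allyl cation, which the symmetric arene captures at the secondary terminus anti to the neighbouring isopropyl group, so the new C1′ centre is set S (trans to the purchased C6′ centre) and the trisubstituted alkene stays in place.

**Step 2**
Reactants: 3 1-{2,4,6-trihydroxy-3-[(1S,6S)-3-methyl-6-(propan-2-yl)cyclohex-2-en-1-yl]phenyl}ethan-1-one; 4 benzoyl chloride
Product: 6 5,7-dihydroxy-6-[(1S,6S)-3-methyl-6-(propan-2-yl)cyclohex-2-en-1-yl]-2-phenyl-4H-chromen-4-one, via 1,3-diketone 5 (not isolated)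
Conditions: LiN(SiMe3)2 (5 equiv), THF, −78 → −10 °C; 4 (1.05 equiv), −78 °C → rt; aq. HCl quench; crude 5 in AcOH/NaOAc, 90 °C
Reagents that add atoms: none
Why: Direct polyanion variant of the Baker–Venkataraman diketone synthesis: only the ketone enolate carbon of the tetralithiated species is acylated by 4, and in buffered acetic acid the free 6′-hydroxyl of 5 (the 2′-hydroxyl is held in the ketone chelate and shielded by the terpene) adds to the benzoyl carbonyl and loses water to give the 4-pyranone with the terpene at C6; no stereocentre is made or touched.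

**Step 3**
Reactants: 6 5,7-dihydroxy-6-[(1S,6S)-3-methyl-6-(propan-2-yl)cyclohex-2-en-1-yl]-2-phenyl-4H-chromen-4-one
Product: 9 (2S)-5,7-dihydroxy-6-[(1S,6S)-3-methyl-6-(propan-2-yl)cyclohex-2-en-1-yl]-2-phenyl-2,3-dihydro-4H-chromen-4-one (the target), via bis-silyl ether 7 (not isolated), via silyl enol ether 8 (not isolated)
Conditions: Cu(OAc)2·H2O (5 mol%), (S)-DTBM-SEGPHOS (5.5 mol%), (EtO)2MeSiH (6 equiv), toluene/THF, 0 °C → rt; then 1 M HCl, THF, 0 °C
Reagents that add atoms: none
Why: Proposed new method: the two phenols are first capped in the flask by copper-catalysed dehydrogenative O-silylation (7); the ligated monovalent copper hydride then delivers hydride to C2 of the flavone enone in a 1,4-sense and σ-bond metathesis with the silane releases silyl enol ether 8, so C2 is set S by the chiral bisphosphine alone (the terpene centres are remote) and is protected from retro-oxa-Michael opening until the mild acidic work-up, while the unactivated trisubstituted alkene is inert to copper hydride; the closest known reaction type is the copper hydride-catalysed asymmetric conjugate reduction of 2-substituted chromones, thiochromones and β,β-disubstituted cyclic enones, extended here to a 2-aryl chromone, which breaks the aromatic benzopyranone system.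

**Compound list**
1 | phloroacetophenone (1-(2,4,6-trihydroxyphenyl)ethan-1-one) | CC(=O)c1c(O)cc(O)cc1O | starting material
2 | (S)-(+)-α-phellandrene, (5S)-2-methyl-5-(propan-2-yl)cyclohexa-1,3-diene | CC1=CC[C@@H](C(C)C)C=C1 | starting material
3 | 1-{2,4,6-trihydroxy-3-[(1S,6S)-3-methyl-6-(propan-2-yl)cyclohex-2-en-1-yl]phenyl}ethan-1-one | CC1=C[C@@H](c2c(O)cc(O)c(C(C)=O)c2O)[C@H](C(C)C)CC1 | intermediate
4 | benzoyl chloride | O=C(Cl)c1ccccc1 | starting material
5 | 1-phenyl-3-{2,4,6-trihydroxy-3-[(1S,6S)-3-methyl-6-(propan-2-yl)cyclohex-2-en-1-yl]phenyl}propane-1,3-dione | CC1=C[C@@H](c2c(O)cc(O)c(C(=O)CC(=O)c3ccccc3)c2O)[C@H](C(C)C)CC1 | intermediate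
6 | 5,7-dihydroxy-6-[(1S,6S)-3-methyl-6-(propan-2-yl)cyclohex-2-en-1-yl]-2-phenyl-4H-chromen-4-one | CC1=C[C@@H](c2c(O)cc3c(c2O)C(=O)C=C(c2ccccc2)O3)[C@H](C(C)C)CC1 | intermediate
7 | 5,7-bis{[diethoxy(methyl)silyl]oxy}-6-[(1S,6S)-3-methyl-6-(propan-2-yl)cyclohex-2-en-1-yl]-2-phenyl-4H-chromen-4-one | CC1=C[C@@H](c2c(O[Si](C)(OCC)OCC)cc3c(c2O[Si](C)(OCC)OCC)C(=O)C=C(c2ccccc2)O3)[C@H](C(C)C)CC1 | intermediate
8 | (2S)-4,5,7-tris{[diethoxy(methyl)silyl]oxy}-6-[(1S,6S)-3-methyl-6-(propan-2-yl)cyclohex-2-en-1-yl]-2-phenyl-2H-chromene | CC1=C[C@@H](c2c(O[Si](C)(OCC)OCC)cc3c(c2O[Si](C)(OCC)OCC)C(O[Si](C)(OCC)OCC)=C[C@@H](c2ccccc2)O3)[C@H](C(C)C)CC1 | intermediate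
9 | (2S)-5,7-dihydroxy-6-[(1S,6S)-3-methyl-6-(propan-2-yl)cyclohex-2-en-1-yl]-2-phenyl-2,3-dihydro-4H-chromen-4-one | CC1=C[C@@H](c2c(O)cc3c(c2O)C(=O)C[C@@H](c2ccccc2)O3)[C@H](C(C)C)CC1 | target

**Step count and risks**
Total steps: 3. Longest linear sequence: 3 steps (1 → 3 → 6 → 9).

Most likely to fail, first: step 3. The electron-rich, 2-aryl-substituted enone may be too unreactive toward copper hydride, or the selectivity may be low. The fallback makes the C2 centre by C–C instead of C–H bond formation and sets out from 3. Claisen formylation of the polyanion of 3 with ethyl formate (LiN(SiMe3)2, THF) gives 3-oxo-3-{2,4,6-trihydroxy-3-[(1S,6S)-3-methyl-6-(propan-2-yl)cyclohex-2-en-1-yl]phenyl}propanal F4. Mild acid (AcOH/NaOAc) closes this to 5,7-dihydroxy-6-[(1S,6S)-3-methyl-6-(propan-2-yl)cyclohex-2-en-1-yl]-4H-chromen-4-one F5. Palladium-catalysed asymmetric conjugate addition of phenylboronic acid (Pd(OCOCF3)2, (R)-t-BuPyOx or its mirror image, NH4PF6, water, ClCH2CH2Cl, 60 °C) then puts the phenyl group on C2 and comes back to the route at 9.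

Second: step 2. The cyclodehydration may close partly through the hindered hydroxyl and give the 8-terpenyl isomer, or the terpene may not survive warm acetic acid. The fallback fixes the pyranone oxygen before the C–C bond and sets out from 2. Compound 2 is coupled with phloroglucinol under the step 1 conditions (one product only, by D3h symmetry) to give 2-[(1S,6S)-3-methyl-6-(propan-2-yl)cyclohex-2-en-1-yl]benzene-1,3,5-triol F2. Its only unhindered hydroxyl, para to the terpene, adds to ethyl 3-phenylpropiolate (K2CO3 cat., acetone) to give ethyl (2Z)-3-{3,5-dihydroxy-4-[(1S,6S)-3-methyl-6-(propan-2-yl)cyclohex-2-en-1-yl]phenoxy}-3-phenylprop-2-enoate F3. Intramolecular Friedel–Crafts acylation (P2O5/MeSO3H, 0 °C → rt, short contact) at either of the two equivalent ortho positions, with loss of ethanol, comes back to the route at 6 with the terpene necessarily at C6.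

Third: step 1. Compound 2 may not be available enantiopure, or it may partly racemise through α-terpinene under the acid. With equimolar amounts, a second alkylation at the remaining ring position of 3 also takes part of the material and leaves a matching part of the acetophenone untouched, so the yield of 3 is expected to be moderate. The fallback takes the terpene from the (R)-limonene pool and sets out from 1. Compound 1 is alkylated with commercial (4R)-p-mentha-2,8-dien-1-ol (BF3·OEt2, CH2Cl2/dioxane, −10 °C) to give 1-{2,4,6-trihydroxy-3-[(1R,6R)-3-methyl-6-(prop-1-en-2-yl)cyclohex-2-en-1-yl]phenyl}ethan-1-one F1. Hydrogenation of the 1,1-disubstituted alkene alone (RhCl(PPh3)3, H2 1 atm, benzene/EtOH) comes back to the route at 3.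

**Further compounds**
F1 | step 1 | 1-{2,4,6-trihydroxy-3-[(1R,6R)-3-methyl-6-(prop-1-en-2-yl)cyclohex-2-en-1-yl]phenyl}ethan-1-one | CC1=C[C@@H](c2c(O)cc(O)c(C(C)=O)c2O)[C@H](C(C)=C)CC1
F2 | step 2 | 2-[(1S,6S)-3-methyl-6-(propan-2-yl)cyclohex-2-en-1-yl]benzene-1,3,5-triol | CC1=C[C@@H](c2c(O)cc(O)cc2O)[C@H](C(C)C)CC1
F3 | step 2 | ethyl (2Z)-3-{3,5-dihydroxy-4-[(1S,6S)-3-methyl-6-(propan-2-yl)cyclohex-2-en-1-yl]phenoxy}-3-phenylprop-2-enoate | CC1=C[C@@H](c2c(O)cc(O/C(=C\C(=O)OCC)c3ccccc3)cc2O)[C@H](C(C)C)CC1
F4 | step 3 | 3-oxo-3-{2,4,6-trihydroxy-3-[(1S,6S)-3-methyl-6-(propan-2-yl)cyclohex-2-en-1-yl]phenyl}propanal | CC1=C[C@@H](c2c(O)cc(O)c(C(=O)CC=O)c2O)[C@H](C(C)C)CC1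
F5 | step 3 | 5,7-dihydroxy-6-[(1S,6S)-3-methyl-6-(propan-2-yl)cyclohex-2-en-1-yl]-4H-chromen-4-one | CC1=C[C@@H](c2c(O)cc3c(c2O)C(=O)C=CO3)[C@H](C(C)C)CC1
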